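**Retrosynthetic overview**

1. The last operation closes both rings from a linear chain: first the γ-lactone (O6–C12 acyl bond), then the ten-membered carbocycle at C7–C8 by an indium Barbier allylation of a C8/C9 keto aldehyde. This also creates the free C8 hydroxyl beside the C9 ketone.
2. The cyclisation precursor carries a 2-(oxiranyl)acrylate (C6–C7 oxirane, C11–C13) that stores the lactone oxygen and the allyl donor. It comes from a 2,3-dihydroxy aldehyde (C6) by chelation-controlled γ-bromoallylation and oxirane closure; the angelate is put on C5 at that stage.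
3. C5 comes from (S)-glycerate, C4 from a chelation-controlled MeMgBr addition to a C4 ketone, and the C6 aldehyde from oxidation of the primary alcohol.
4. The C3–C4 bond is made by a Grignard/Weinreb coupling. C10 and C1–C3 come from (S)-β-citronellene, whose vinyl group is the latent C8/C9 keto aldehyde.

Assumption: (S)-β-citronellene, methyl (S)-2,2-dimethyl-1,3-dioxolane-4-carboxylate, methyl 2-(bromomethyl)acrylate and angelic anhydride are taken as catalogue chemicals. Atom locants (C1–C13) follow germacrane numbering: C1–C3 ring CH2, C4 tertiary carbinol, C5 angeloyloxy carbon, C6 lactone O–CH, C7 ring-fusion CH, C8 secondary carbinol, C9 ketone, C10 CH–CH3, C11–C13 methylene lactone. The target is 4R,5S,6R,7S,8S,10S.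

**Route**

Step 1
Reactants: 1 (3S)-3,7-dimethylocta-1,6-diene
Product: 3 (4S)-4-methylhex-5-en-1-ol, via (4S)-4-methylhex-5-enal 2 (not isolated)
Conditions: O3 (1.0 equiv), CH2Cl2/MeOH, −78 °C; then NaBH4, −78→23 °C
Reagents that add atoms: ozone ([O-][O+]=O)
Why: Chemoselective ozonolysis with reductive work-up: the electron-rich trisubstituted alkene is ozonised far faster than the vinyl group, and borohydride reduces the aldehyde without touching the C10 stereocentre.

Step 2
Reactants: 3 (4S)-4-methylhex-5-en-1-ol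
Product: 4 (3S)-6-bromo-3-methylhex-1-ene
Conditions: CBr4, PPh3, CH2Cl2, 0 °C
Reagents that add atoms: carbon tetrabromide (BrC(Br)(Br)Br)
Why: Appel reaction of a primary alcohol, with no stereocentre involved.

Step 3
Reactants: 5 methyl (4S)-2,2-dimethyl-1,3-dioxolane-4-carboxylate
Product: 6 (4S)-N-methoxy-N,2,2-trimethyl-1,3-dioxolane-4-carboxamide
Conditions: MeNH(OMe)·HCl, iPrMgCl, THF, −20 °C
Reagents that add atoms: N,O-dimethylhydroxylamine hydrochloride (CNOC.Cl)
Why: Weinreb amide formation by aminolysis of the ester with the chloromagnesium amide, under conditions known not to epimerise the α-alkoxy centre (future C5).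

Step 4
Reactants: 4 (3S)-6-bromo-3-methylhex-1-ene; 6 (4S)-N-methoxy-N,2,2-trimethyl-1,3-dioxolane-4-carboxamide
Product: 8 (5S)-1-[(4S)-2,2-dimethyl-1,3-dioxolan-4-yl]-5-methylhept-6-en-1-one, via alkylmagnesium bromide 7 (not isolated)
Conditions: Mg, THF, 23 °C; then 6, −78→0 °C; aq. NH4Cl
Reagents that add atoms: none
Why: Grignard formation followed by Weinreb ketone synthesis, where the chelated tetrahedral intermediate stops over-addition and C5 is not enolised.

Step 5
Reactants: 8 (5S)-1-[(4S)-2,2-dimethyl-1,3-dioxolan-4-yl]-5-methylhept-6-en-1-one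
Product: 10 (2S,3R,7S)-3,7-dimethylnon-8-ene-1,2,3-triol, via tertiary alcohol acetonide 9 (not isolated)
Conditions: MeMgBr, Et2O, −78 °C; then 2 M HCl, THF, 23 °C
Reagents that add atoms: methylmagnesium bromide (C[Mg]Br)
Why: Chelation-controlled (Cram chelate) Grignard addition: magnesium bridges the ketone oxygen and the α-oxygen of the dioxolane, methyl attacks from the side of the C5 hydrogen and sets C4 as R, and aqueous acid then hydrolyses the acetonide (acetal hydrolysis).

Step 6
Reactants: 10 (2S,3R,7S)-3,7-dimethylnon-8-ene-1,2,3-triol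
Product: 11 (2R,3R,7S)-2,3-dihydroxy-3,7-dimethylnon-8-enal
Conditions: TEMPO (10 mol %), PhI(OAc)2, CH2Cl2, 23 °C
Reagents that add atoms: none
Why: TEMPO/PhI(OAc)2 oxidation: the oxoammonium salt oxidises the primary alcohol much faster than the secondary one and cannot oxidise the tertiary one, and the anhydrous medium stops at the aldehyde (used crude).

Step 7
Reactants: 12 methyl 2-(bromomethyl)prop-2-enoate
Product: 14 methyl (2Z)-3-bromo-2-(bromomethyl)prop-2-enoate, via tribromo ester 13 (not isolated)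
Conditions: Br2, CH2Cl2, 0 °C; then Et3N, 0→23 °C
Reagents that add atoms: bromine (BrBr)
Why: Bromine addition to the acrylate followed by E1cB-type dehydrobromination returns the conjugated ester as the vinyl bromide; its geometry does not matter for step 8.

Step 8
Reactants: 11 (2R,3R,7S)-2,3-dihydroxy-3,7-dimethylnon-8-enal; 14 methyl (2Z)-3-bromo-2-(bromomethyl)prop-2-enoate
Product: 17 methyl 2-{(3S)-3-[(1S,2R,6S)-1,2-dihydroxy-2,6-dimethyloct-7-en-1-yl]oxiran-2-yl}prop-2-enoate, via bromoallylindium 15 (not isolated), via bromohydrin 16 (not isolated)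
Conditions: In powder (1.3 equiv), 14 (2 equiv), THF/H2O 1:1, 23 °C; then K2CO3, 23 °C
Reagents that add atoms: none
Why: Proposed new method: indium inserts only into the allylic C–Br bond of 14 and the γ-bromoallylindium adds through its bromine-bearing carbon to the aldehyde (Barbier allylation in water), with trivalent indium chelated between the aldehyde and the free α-hydroxyl so that the allyl group arrives syn to that hydroxyl and sets C6, after which carbonate closes the bromohydrin to the oxirane (intramolecular Williamson, C7 epimers both usable); the closest known chemistry is the γ-bromoallylindium reagent from 1,3-dibromopropene and the chelation-controlled indium allylation of α-hydroxy aldehydes.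

Step 9
Reactants: 17 methyl 2-{(3S)-3-[(1S,2R,6S)-1,2-dihydroxy-2,6-dimethyloct-7-en-1-yl]oxiran-2-yl}prop-2-enoate; 18 (2Z)-2-methylbut-2-enoic anhydride
Product: 19 methyl 2-{(3R)-3-[(1S,2R,6S)-2-hydroxy-2,6-dimethyl-1-{[(2Z)-2-methylbut-2-enoyl]oxy}oct-7-en-1-yl]oxiran-2-yl}prop-2-enoate
Conditions: LiN(SiMe3)2 (1.1 equiv), THF, −78 °C; 18, −78→−40 °C; aq. NH4Cl
Reagents that add atoms: none
Why: Acylation of the lithium alkoxide with angelic anhydride: only the secondary C5 hydroxyl reacts (the tertiary C4 hydroxyl is too hindered), the cold amine-free conditions do not isomerise angelate to tiglate, and the C6 oxygen is masked in the oxirane.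

Step 10
Reactants: 19 methyl 2-{(3R)-3-[(1S,2R,6S)-2-hydroxy-2,6-dimethyl-1-{[(2Z)-2-methylbut-2-enoyl]oxy}oct-7-en-1-yl]oxiran-2-yl}prop-2-enoate
Product: 20 methyl 2-{(3R)-3-[(1S,2R,6S)-2,7,8-trihydroxy-2,6-dimethyl-1-{[(2Z)-2-methylbut-2-enoyl]oxy}octyl]oxiran-2-yl}prop-2-enoate
Conditions: OsO4 (2 mol %), NMO (1.2 equiv), acetone/H2O, 0 °C
Reagents that add atoms: N-methylmorpholine N-oxide (C[N+]1([O-])CCOCC1), water (O), osmium tetroxide as oxygen carrier (O=[Os](=O)(=O)=O)
Why: Upjohn dihydroxylation: OsO4 reacts with the isolated monosubstituted alkene much faster than with the conjugated acrylate and angelate alkenes, and the new carbinol centre (C9, unselective) is erased in step 11.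

Step 11
Reactants: 20 methyl 2-{(3R)-3-[(1S,2R,6S)-2,7,8-trihydroxy-2,6-dimethyl-1-{[(2Z)-2-methylbut-2-enoyl]oxy}octyl]oxiran-2-yl}prop-2-enoate
Product: 21 methyl 2-{(3R)-3-[(1S,2R,6S)-2-hydroxy-2,6-dimethyl-1-{[(2Z)-2-methylbut-2-enoyl]oxy}-7,8-dioxooctyl]oxiran-2-yl}prop-2-enoate
Conditions: IBX (3 equiv), DMSO, 23 °C
Reagents that add atoms: none
Why: Hypervalent-iodine oxidation: IBX takes both hydroxyls of a 1,2-diol to the 1,2-dicarbonyl without C–C cleavage, leaves the tertiary alcohol alone, and is neutral enough not to epimerise C10.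

Step 12
Reactants: 21 methyl 2-{(3R)-3-[(1S,2R,6S)-2-hydroxy-2,6-dimethyl-1-{[(2Z)-2-methylbut-2-enoyl]oxy}-7,8-dioxooctyl]oxiran-2-yl}prop-2-enoate
Product: 24 CNP0311008.1 (4R,5S,6R,7S,8S,10S)-5-angeloyloxy-4,8-dihydroxy-9-oxogermacr-11(13)-en-12,6-olide, via bromomethyl butenolide 22 (not isolated), via allylindium 23 (not isolated)
Conditions: MgBr2·OEt2 (1.5 equiv), THF, 0→23 °C; then added over 10 h to In powder, DMF, 40 °C (2 mM); H2O
Reagents that add atoms: none
Why: Proposed new method: MgBr2 opens the 2-(oxiranyl)acrylate with bromide at the allylic position (SN2 or SN2′, the allylic bromides equilibrating under bromide) and the magnesium alkoxide freed on C6 closes onto the methyl ester to give the γ-lactone 22 (first ring), then indium inserts into the allylic C–Br bond and allylindium 23 attacks the aldehyde of the keto aldehyde through its γ-carbon C7, anti to the C6 substituent (trans-lactone, C7 S) and through a chair Zimmerman–Traxler transition state in which the ring fixes the reagent as an E-type allyl donor (C6/C8-OH anti, C8 S), closing the ten-membered ring and leaving the ketone untouched; the closest known chemistry is the indium- or zinc-mediated Barbier allylation of aldehydes with 3-(bromomethyl)furan-2(5H)-one and the halide opening of vinyl oxiranes.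

**Compound list**

1 | (3S)-3,7-dimethylocta-1,6-diene, (S)-β-citronellene | C=C[C@@H](C)CCC=C(C)C | starting material
2 | (4S)-4-methylhex-5-enal | C=C[C@@H](C)CCC=O | intermediate
3 | (4S)-4-methylhex-5-en-1-ol | C=C[C@@H](C)CCCO | intermediate
4 | (3S)-6-bromo-3-methylhex-1-ene | C=C[C@@H](C)CCCBr | intermediate
5 | methyl (4S)-2,2-dimethyl-1,3-dioxolane-4-carboxylate | COC(=O)[C@@H]1COC(C)(C)O1 | starting material
6 | (4S)-N-methoxy-N,2,2-trimethyl-1,3-dioxolane-4-carboxamide | CON(C)C(=O)[C@@H]1COC(C)(C)O1 | intermediate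
7 | [(4S)-4-methylhex-5-en-1-yl]magnesium bromide | C=C[C@@H](C)CCC[Mg]Br | intermediate
8 | (5S)-1-[(4S)-2,2-dimethyl-1,3-dioxolan-4-yl]-5-methylhept-6-en-1-one | C=C[C@@H](C)CCCC(=O)[C@@H]1COC(C)(C)O1 | intermediate
9 | (2R,6S)-2-[(4S)-2,2-dimethyl-1,3-dioxolan-4-yl]-6-methyloct-7-en-2-ol | C=C[C@@H](C)CCC[C@@](C)(O)[C@@H]1COC(C)(C)O1 | intermediate
10 | (2S,3R,7S)-3,7-dimethylnon-8-ene-1,2,3-triol | C=C[C@@H](C)CCC[C@@](C)(O)[C@@H](O)CO | intermediate
11 | (2R,3R,7S)-2,3-dihydroxy-3,7-dimethylnon-8-enal | C=C[C@@H](C)CCC[C@@](C)(O)[C@@H](O)C=O | intermediate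
12 | methyl 2-(bromomethyl)prop-2-enoate | C=C(CBr)C(=O)OC | starting material
13 | methyl 2,3-dibromo-2-(bromomethyl)propanoate | COC(=O)C(Br)(CBr)CBr | intermediate
14 | methyl (2Z)-3-bromo-2-(bromomethyl)prop-2-enoate | COC(=O)/C(CBr)=C/Br | intermediate
15 | methyl 3-bromo-2-[(dibromoindiganyl)methyl]prop-2-enoate | COC(=O)C(C[In](Br)Br)=CBr | intermediate
16 | methyl (4S,5S,6R,10S)-3-bromo-4,5,6-trihydroxy-6,10-dimethyl-2-methylidenedodec-11-enoate (C3 epimers) | C=C[C@@H](C)CCC[C@@](C)(O)[C@@H](O)[C@H](O)C(Br)C(=C)C(=O)OC | intermediate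
17 | methyl 2-{(3S)-3-[(1S,2R,6S)-1,2-dihydroxy-2,6-dimethyloct-7-en-1-yl]oxiran-2-yl}prop-2-enoate (oxirane C2 epimers) | C=C[C@@H](C)CCC[C@@](C)(O)[C@@H](O)[C@@H]1OC1C(=C)C(=O)OC | intermediate
18 | (2Z)-2-methylbut-2-enoic anhydride, angelic anhydride | C/C=C(/C)C(=O)OC(=O)/C(C)=C\C | starting material
19 | methyl 2-{(3R)-3-[(1S,2R,6S)-2-hydroxy-2,6-dimethyl-1-{[(2Z)-2-methylbut-2-enoyl]oxy}oct-7-en-1-yl]oxiran-2-yl}prop-2-enoate (oxirane C2 epimers) | C=C[C@@H](C)CCC[C@@](C)(O)[C@@H](OC(=O)/C(C)=C\C)[C@@H]1OC1C(=C)C(=O)OC | intermediate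
20 | methyl 2-{(3R)-3-[(1S,2R,6S)-2,7,8-trihydroxy-2,6-dimethyl-1-{[(2Z)-2-methylbut-2-enoyl]oxy}octyl]oxiran-2-yl}prop-2-enoate (C7 and oxirane C2 epimers) | OCC(O)[C@@H](C)CCC[C@@](C)(O)[C@@H](OC(=O)/C(C)=C\C)[C@@H]1OC1C(=C)C(=O)OC | intermediate
21 | methyl 2-{(3R)-3-[(1S,2R,6S)-2-hydroxy-2,6-dimethyl-1-{[(2Z)-2-methylbut-2-enoyl]oxy}-7,8-dioxooctyl]oxiran-2-yl}prop-2-enoate (oxirane C2 epimers) | O=CC(=O)[C@@H](C)CCC[C@@](C)(O)[C@@H](OC(=O)/C(C)=C\C)[C@@H]1OC1C(=C)C(=O)OC | intermediate
22 | (1S,2R,6S)-1-[(2R)-4-(bromomethyl)-5-oxo-2,5-dihydrofuran-2-yl]-2-hydroxy-2,6-dimethyl-7,8-dioxooctyl (2Z)-2-methylbut-2-enoate | O=CC(=O)[C@@H](C)CCC[C@@](C)(O)[C@@H](OC(=O)/C(C)=C\C)[C@@H]1OC(=O)C(CBr)=C1 | intermediate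
23 | (1S,2R,6S)-1-{(2R)-4-[(dibromoindiganyl)methyl]-5-oxo-2,5-dihydrofuran-2-yl}-2-hydroxy-2,6-dimethyl-7,8-dioxooctyl (2Z)-2-methylbut-2-enoate | O=CC(=O)[C@@H](C)CCC[C@@](C)(O)[C@@H](OC(=O)/C(C)=C\C)[C@@H]1OC(=O)C(C[In](Br)Br)=C1 | intermediate
24 | CNP0311008.1, (4R,5S,6R,7S,8S,10S)-5-angeloyloxy-4,8-dihydroxy-9-oxogermacr-11(13)-en-12,6-olide | C=C1C(=O)O[C@@H]2[C@@H]1[C@H](O)C(=O)[C@@H](C)CCC[C@@](C)(O)[C@H]2OC(=O)/C(C)=C\C | target

**Totals**

Total step count: 12. Longest linear sequence: 10 steps (1, 2, 4, 5, 6, 8, 9, 10, 11, 12); steps 3 and 7 are side branches.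

**Steps most likely to fail**

Step 12. The risks are oligomerisation at the ten-membered ring closure and 5-exo attack of the free C4 hydroxyl on the activated oxirane (tetrahydrofuran formation). A 1,2-shift of the angelate to the freed C6 alkoxide could also precede lactonisation, and the C8 configuration may deviate from the chair prediction inside the macrocyclic transition state. The fallback sets out from 21 and comes back at 24. Compound 21 is treated at high dilution in THF with catalytic Pd2(dba)3/tri(2-furyl)phosphine and InI. Zerovalent palladium ionises the vinyl oxirane to a π-allylpalladium alkoxide, whose syn/anti equilibration lets the alkoxide reach the ester and lactonise. InI then reduces the π-allyl complex to allylindium 23, which cyclises as before. No bromide Lewis acid and no allyl bromide are present, and no new isolable compound is made.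

Step 8. The risks are a second indium insertion into the allylic bromide of 16 (reduction or double allylation), a modest syn/anti ratio at C6, and Payne rearrangement or ester hydrolysis in the carbonate stage. The fallback sets out from 14 and 11 and comes back at 17. Compound 14 is borylated (B2pin2, CuCl, KOtBu, THF) to the allylboronate methyl (2E)-3-bromo-2-[(4,4,5,5-tetramethyl-1,3,2-dioxaborolan-2-yl)methyl]prop-2-enoate F1. This adds to aldehyde 11 through a closed chair transition state with no reducing metal present (γ-haloallylboration), boron binding the free α-hydroxyl. Hydrolysis gives bromohydrin 16, and K2CO3 closes it to 17.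

Step 9. The risks are the hindered carbinol next to a fully substituted carbon, angelate-to-tiglate isomerisation, and an alkoxide sitting beside the oxirane. The fallback sets out from 17 and comes back at 19. Compound 17 is esterified with 2-[bis(2,2,2-trifluoroethoxy)phosphoryl]propanoic acid (DCC, DMAP, CH2Cl2) to the phosphonate ester methyl 2-{(3R)-3-[(1S,2R,6S)-1-({2-[bis(2,2,2-trifluoroethoxy)phosphoryl]propanoyl}oxy)-2-hydroxy-2,6-dimethyloct-7-en-1-yl]oxiran-2-yl}prop-2-enoate F2. The Z-alkene is then built on the substrate by Still–Gennari olefination with acetaldehyde (KN(SiMe3)2, 18-crown-6, THF, −78 °C), giving 19.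

**Further compounds**

F1 | step 8 | methyl (2E)-3-bromo-2-[(4,4,5,5-tetramethyl-1,3,2-dioxaborolan-2-yl)methyl]prop-2-enoate | COC(=O)/C(CB1OC(C)(C)C(C)(C)O1)=C/Br
F2 | step 9 | methyl 2-{(3R)-3-[(1S,2R,6S)-1-({2-[bis(2,2,2-trifluoroethoxy)phosphoryl]propanoyl}oxy)-2-hydroxy-2,6-dimethyloct-7-en-1-yl]oxiran-2-yl}prop-2-enoate | C=C[C@@H](C)CCC[C@@](C)(O)[C@@H](OC(=O)C(C)P(=O)(OCC(F)(F)F)OCC(F)(F)F)[C@@H]1OC1C(=C)C(=O)OC
F0 | step 12 | none | none
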